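The C1–O bond of the quaternary carbinol is formed late, on a six-membered ring taken intact from (−)-shikimic acid. In the target the tertiary O1 and the free O3 are cis-1,3 on the cyclohexane ring. In a shikimate ester the allylic C3 hydroxyl flanks the C1=C2 alkene and can therefore guide an incoming oxygen to the face of C1 on which it sits. A VO(acac)2/t-BuOOH epoxidation of tert-butyl 4,5-di-O-(4-acetoxycinnamoyl)shikimate, whose only free hydroxyl is O3, sets C1 and C2 in one operation. The surplus C2–O bond is then removed (iodide opening, radical reduction) and acid unmasks the target.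

Key step: step 8

Remark on the chemistry: quinate numbering with C1 as the quaternary carbinol is used, so the free secondary hydroxyl is O3 (cis to O4) and the esters sit on O4 and O5. The tert-butyl ester is put on only after the 4,5-diacetal has been hydrolysed, because it would not outlast the aqueous trifluoroacetic acid which that hydrolysis needs.

Step 1
Reactants: 1 (−)-shikimic acid
Product: 2 methyl 4,5-O-[(2S,3S)-2,3-dimethoxybutane-2,3-diyl]shikimate
Conditions: butane-2,3-dione, HC(OMe)3, CSA (cat.), MeOH, reflux; then Et3N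
Reagents that add atoms: butane-2,3-dione CC(=O)C(C)=O; methanol CO; trimethyl orthoformate COC(OC)OC (water scavenger that also supplies methoxy groups)
Why: Fischer esterification and acid-catalysed diacetal formation run in the same pot, and of the three hydroxyls only the trans-diequatorial O4/O5 pair can close the trans-fused dioxane with both methoxy groups axial (anomeric control of the two new acetal centres, both S), so the allylic O3 stays free.

Step 2
Reactants: 2 methyl 4,5-O-[(2S,3S)-2,3-dimethoxybutane-2,3-diyl]shikimate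
Product: 3 methyl 3-O-(tert-butyldiphenylsilyl)-4,5-O-[(2S,3S)-2,3-dimethoxybutane-2,3-diyl]shikimate
Conditions: TBDPSCl, imidazole, DMAP (cat.), DMF, rt to 40 °C
Reagents that add atoms: tert-butyl(chloro)diphenylsilane CC(C)(C)[Si](Cl)(c1ccccc1)c1ccccc1
Why: Imidazole-promoted silyl ether formation at the only free hydroxyl; tert-butyldiphenylsilyl is chosen because it should outlast the aqueous trifluoroacetic acid of step 3 and can later be removed by fluoride without base.

Step 3
Reactants: 3 methyl 3-O-(tert-butyldiphenylsilyl)-4,5-O-[(2S,3S)-2,3-dimethoxybutane-2,3-diyl]shikimate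
Product: 5 3-O-(tert-butyldiphenylsilyl)shikimic acid, via lithium carboxylate of the silylated diacetal 4 (not isolated)
Conditions: LiOH·H2O, THF/MeOH/H2O, rt; evaporate organic solvents; then TFA/H2O (9:1), CH2Cl2, 0 °C to rt
Reagents that add atoms: lithium hydroxide [Li+].[OH-]
Why: Ester saponification, done while O3 has no free neighbouring hydroxyl so that the silyl group cannot migrate, is followed in the same flask by acid-catalysed hydrolysis of the diacetal, which the acid-stable silyl ether and the ester-deactivated allylic C3–O bond should survive.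

Step 4
Reactants: 5 3-O-(tert-butyldiphenylsilyl)shikimic acid
Product: 6 tert-butyl 3-O-(tert-butyldiphenylsilyl)shikimate
Conditions: t-BuOC(=NH)CCl3, CH2Cl2/cyclohexane, rt
Reagents that add atoms: tert-butyl 2,2,2-trichloroacetimidate CC(C)(C)OC(=N)C(Cl)(Cl)Cl
Why: Acid-promoted O-alkylation by a trichloroacetimidate, in which the carboxylic acid protonates the imidate and captures the tert-butyl cation whereas the two secondary hydroxyls would need a Lewis acid to react.

Step 5
Reactants: 7 p-coumaric acid
Product: 8 (E)-4-acetoxycinnamic acid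
Conditions: Ac2O, pyridine, DMAP (cat.), rt; then H2O
Reagents that add atoms: acetic anhydride CC(=O)OC(C)=O
Why: O-Acetylation of the phenol under nucleophilic catalysis; the mixed anhydride formed at the carboxyl group is hydrolysed again in the aqueous work-up.

Step 6
Reactants: 6 tert-butyl 3-O-(tert-butyldiphenylsilyl)shikimate; 8 (E)-4-acetoxycinnamic acid (two equivalents are consumed, one for each hydroxyl)
Product: 10 tert-butyl 4,5-di-O-[(E)-4-acetoxycinnamoyl]-3-O-(tert-butyldiphenylsilyl)shikimate, via (E)-4-acetoxycinnamoyl chloride 9 (not isolated)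
Conditions: 8 (2.6 equiv), (COCl)2, DMF (cat.), CH2Cl2, 0 °C to rt, evaporate; then 6 (1 equiv), pyridine, DMAP, CH2Cl2, 0 °C to rt
Reagents that add atoms: second equivalent of (E)-4-acetoxycinnamic acid O=C(O)/C=C/c1ccc(OC(C)=O)cc1 (compound 8, activated as 9 like the first equivalent; it supplies the second 4-acetoxycinnamoyl group)
Why: Acid chloride formation with oxalyl chloride/DMF is followed by DMAP-catalysed esterification of both secondary hydroxyls, each of which consumes one molecule of 9, so that the acid chloride is used in excess over two equivalents, the E alkenes and the C3 to C5 stereocentres being spectators.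

Step 7
Reactants: 10 tert-butyl 4,5-di-O-[(E)-4-acetoxycinnamoyl]-3-O-(tert-butyldiphenylsilyl)shikimate
Product: 11 tert-butyl 4,5-di-O-[(E)-4-acetoxycinnamoyl]shikimate
Conditions: HF·pyridine, pyridine, THF, 0 °C to rt
Reagents that add atoms: none
Why: Fluoride-mediated desilylation under weakly acidic, non-nucleophilic conditions, chosen so that the aryl acetates and the tert-butyl ester are spared and the O4 acyl group does not migrate to the liberated cis O3 as it could under basic fluoride.

Step 8
Reactants: 11 tert-butyl 4,5-di-O-[(E)-4-acetoxycinnamoyl]shikimate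
Product: 12 tert-butyl 4,5-di-O-[(E)-4-acetoxycinnamoyl]-1,2-epoxy-3-hydroxycyclohexane-1-carboxylate (C3 to C5 as in shikimate; oxirane oxygen cis to O3)
Conditions: VO(acac)2 (cat.), anhydrous t-BuOOH in decane, 4 Å molecular sieves, toluene, rt to 60 °C
Reagents that add atoms: tert-butyl hydroperoxide CC(C)(C)OO
Why: VO(acac)2 is oxidised by t-BuOOH to a pentavalent vanadium alkoxide that binds both the C3 hydroxyl (as a vanadate ester) and the alkylperoxide, and the activated peroxide oxygen is transferred to C1=C2 inside this complex, making the C1–O and C2–O bonds together and releasing tert-butanol. The closest known reaction type is the hydroxyl-directed, VO(acac)2-catalysed epoxidation of cyclic allylic alcohols with t-BuOOH; an ester-conjugated alkene lies at the slow end of its scope, which is why the risk of the route is placed here. The oxirane is the one ring closed, and it closes in the 3-exo mode, the alkene carbons attacking the metal-bound peroxide oxygen with loss of tert-butoxide. The two new stereocentres C1 and C2 are both set by the existing C3 stereocentre, since the tether can reach only the ring face that carries O3; the C1–O bond is therefore cis to O3, as the quinate requires. The step needs facial selectivity, chemoselectivity for the ring alkene over the two cinnamate alkenes, and epoxidation in preference to oxidation of the carbinol to the enone; the pseudoaxial allylic O3–H supplies the first two (no other alkene has a hydroxyl to bind the metal), and anhydrous conditions with a moderate temperature are meant to hold back the third.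

Step 9
Reactants: 12 tert-butyl 4,5-di-O-[(E)-4-acetoxycinnamoyl]-1,2-epoxy-3-hydroxycyclohexane-1-carboxylate
Product: 13 tert-butyl 4,5-di-O-[(E)-4-acetoxycinnamoyl]-2-iodoquinate (iodine at C2 trans to O1)
Conditions: MgI2 (anhydrous), toluene/Et2O, −40 °C to 0 °C; cold aqueous Na2S2O3/NH4Cl work-up, product used crude
Reagents that add atoms: magnesium diiodide [Mg+2].[I-].[I-]
Why: Lewis-acid-assisted SN2 opening of the oxirane by iodide (iodohydrin formation): C1 is quaternary and deactivated by the ester, so iodide attacks the secondary C2 from the face opposite the oxirane oxygen in a trans-diaxial opening that leads directly to the quinate chair, and C1 keeps its oxygen and its configuration.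

Step 10
Reactants: 13 tert-butyl 4,5-di-O-[(E)-4-acetoxycinnamoyl]-2-iodoquinate
Product: 14 tert-butyl 4,5-di-O-[(E)-4-acetoxycinnamoyl]quinate
Conditions: Bu3SnH, AIBN (cat.), toluene, 70 °C
Reagents that add atoms: none
Why: Radical chain dehalogenation, in which the secondary C2 radical has no β-substituent prone to fragment and should take hydrogen from Bu3SnH faster than it can add to a cinnamate, leaving a methylene at C2 so that no stereocentre is at stake.

Step 11
Reactants: 14 tert-butyl 4,5-di-O-[(E)-4-acetoxycinnamoyl]quinate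
Product: 16 target, via 4,5-di-O-[(E)-4-acetoxycinnamoyl]quinic acid 15 (not isolated)
Conditions: TFA/CH2Cl2 (1:1), rt, evaporate; then 2 M aqueous HCl/THF (1:1), rt, light excluded; reversed-phase chromatography
Reagents that add atoms: none
Why: Acidolysis of the tert-butyl ester (loss of 2-methylpropene while the phenols are still masked) followed by acid-catalysed hydrolysis of the two aryl acetates, which are much more labile than the alkyl cinnamates; staying acidic throughout avoids the base-induced acyl migration of acylquinic acids.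

Compound list

1 | (−)-shikimic acid | O[C@@H]1[C@H](O)C=C(C(=O)O)C[C@H]1O | starting material
2 | methyl 4,5-O-[(2S,3S)-2,3-dimethoxybutane-2,3-diyl]shikimate | COC(=O)C1=C[C@@H](O)[C@H]2O[C@](C)(OC)[C@@](C)(OC)O[C@@H]2C1 | intermediate
3 | methyl 3-O-(tert-butyldiphenylsilyl)-4,5-O-[(2S,3S)-2,3-dimethoxybutane-2,3-diyl]shikimate | COC(=O)C1=C[C@@H](O[Si](c3ccccc3)(c4ccccc4)C(C)(C)C)[C@H]2O[C@](C)(OC)[C@@](C)(OC)O[C@@H]2C1 | intermediate
4 | lithium 3-O-(tert-butyldiphenylsilyl)-4,5-O-[(2S,3S)-2,3-dimethoxybutane-2,3-diyl]shikimate | [Li+].[O-]C(=O)C1=C[C@@H](O[Si](c3ccccc3)(c4ccccc4)C(C)(C)C)[C@H]2O[C@](C)(OC)[C@@](C)(OC)O[C@@H]2C1 | intermediate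
5 | 3-O-(tert-butyldiphenylsilyl)shikimic acid | O[C@@H]1[C@H](O[Si](c2ccccc2)(c3ccccc3)C(C)(C)C)C=C(C(=O)O)C[C@H]1O | intermediate
6 | tert-butyl 3-O-(tert-butyldiphenylsilyl)shikimate | O[C@@H]1[C@H](O[Si](c2ccccc2)(c3ccccc3)C(C)(C)C)C=C(C(=O)OC(C)(C)C)C[C@H]1O | intermediate
7 | p-coumaric acid | O=C(O)/C=C/c1ccc(O)cc1 | starting material
8 | (E)-4-acetoxycinnamic acid | O=C(O)/C=C/c1ccc(OC(C)=O)cc1 | intermediate
9 | (E)-4-acetoxycinnamoyl chloride | O=C(Cl)/C=C/c1ccc(OC(C)=O)cc1 | intermediate
10 | tert-butyl 4,5-di-O-[(E)-4-acetoxycinnamoyl]-3-O-(tert-butyldiphenylsilyl)shikimate | O=C(/C=C/c1ccc(OC(C)=O)cc1)O[C@@H]2[C@H](O[Si](c5ccccc5)(c6ccccc6)C(C)(C)C)C=C(C(=O)OC(C)(C)C)C[C@H]2OC(=O)/C=C/c3ccc(OC(C)=O)cc3 | intermediate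
11 | tert-butyl 4,5-di-O-[(E)-4-acetoxycinnamoyl]shikimate | O=C(/C=C/c1ccc(OC(C)=O)cc1)O[C@@H]2[C@H](O)C=C(C(=O)OC(C)(C)C)C[C@H]2OC(=O)/C=C/c3ccc(OC(C)=O)cc3 | intermediate
12 | tert-butyl 4,5-di-O-[(E)-4-acetoxycinnamoyl]-1,2-epoxy-3-hydroxycyclohexane-1-carboxylate, oxirane oxygen cis to O3 | O=C(/C=C/c1ccc(OC(C)=O)cc1)O[C@@H]2[C@H](O)[C@@H]3O[C@]3(C(=O)OC(C)(C)C)C[C@H]2OC(=O)/C=C/c4ccc(OC(C)=O)cc4 | intermediate
13 | tert-butyl 4,5-di-O-[(E)-4-acetoxycinnamoyl]-2-iodoquinate, iodine at C2 trans to O1 | O=C(/C=C/c1ccc(OC(C)=O)cc1)O[C@@H]2[C@H](O)[C@@H](I)[C@@](O)(C(=O)OC(C)(C)C)C[C@H]2OC(=O)/C=C/c3ccc(OC(C)=O)cc3 | intermediate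
14 | tert-butyl 4,5-di-O-[(E)-4-acetoxycinnamoyl]quinate | O=C(/C=C/c1ccc(OC(C)=O)cc1)O[C@@H]2[C@H](O)C[C@@](O)(C(=O)OC(C)(C)C)C[C@H]2OC(=O)/C=C/c3ccc(OC(C)=O)cc3 | intermediate
15 | 4,5-di-O-[(E)-4-acetoxycinnamoyl]quinic acid | O=C(/C=C/c1ccc(OC(C)=O)cc1)O[C@@H]2[C@H](O)C[C@@](O)(C(=O)O)C[C@H]2OC(=O)/C=C/c3ccc(OC(C)=O)cc3 | intermediate
16 | target | O=C(/C=C/c1ccc(O)cc1)O[C@@H]1[C@H](O)C[C@@](O)(C(=O)O)C[C@H]1OC(=O)/C=C/c1ccc(O)cc1 | target

Total step count: 11. Longest linear sequence: 10 steps (steps 1 to 4 and 6 to 11, from 1 to 16).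

Steps most likely to fail

Step 8. Oxygen transfer to the ester-conjugated C1=C2 bond may be so slow that it is outrun by oxidation of the C3 carbinol to the enone (followed by loss of the C5 acyloxy group and aromatisation) or by unproductive peroxide decomposition. The fallback gives up the late oxidation of C1 and takes the C1–O bond from the chiral pool. It sets out from acid 8 (converted into 9 as in step 6) together with purchased (−)-quinic acid F1 and comes back to the route at 14. F1 is put through the operations of steps 1 to 4. Butane-2,3-dione, HC(OMe)3 and CSA in methanol should give methyl 4,5-O-[(2S,3S)-2,3-dimethoxybutane-2,3-diyl]quinate F2, since again only the trans-4,5-diol can form the diacetal. TBDPSCl and imidazole should silylate the secondary O3 and leave the tertiary O1 alone, giving methyl 3-O-(tert-butyldiphenylsilyl)-4,5-O-[(2S,3S)-2,3-dimethoxybutane-2,3-diyl]quinate F3. LiOH should give lithium 3-O-(tert-butyldiphenylsilyl)-4,5-O-[(2S,3S)-2,3-dimethoxybutane-2,3-diyl]quinate F4, and aqueous TFA should then give 3-O-(tert-butyldiphenylsilyl)quinic acid F5. The trichloroacetimidate should give tert-butyl 3-O-(tert-butyldiphenylsilyl)quinate F6. Acylation with an excess of 9 in pyridine/DMAP consumes two equivalents of the acid chloride, one for O4 and one for O5, while the tertiary O1 should not react. It should give tert-butyl 4,5-di-O-[(E)-4-acetoxycinnamoyl]-3-O-(tert-butyldiphenylsilyl)quinate F7. HF·pyridine as in step 7 should then give 14.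

Step 9. The Lewis acid may trigger a 1,2-shift with ring contraction of the magnesium alkoxide of the iodohydrin, or cleave the tert-butyl ester, before iodide has displaced the hindered C2–O bond. The iodohydrin may also close back to the oxirane during work-up. The fallback replaces the halide/Lewis acid pair by a soft selenium nucleophile delivered by silyl transfer. It sets out from 12 and comes back at 14. PhSeSiMe3 (excess) with catalytic ZnI2 in CH2Cl2 should open the oxirane at C2 with inversion and silylate both O1 and the free O3. This should give tert-butyl 4,5-di-O-[(E)-4-acetoxycinnamoyl]-2-(phenylselanyl)-1,3-bis-O-(trimethylsilyl)quinate F8, with selenium at C2 trans to O1. Methanol with a trace of citric acid should remove the trimethylsilyl groups to give tert-butyl 4,5-di-O-[(E)-4-acetoxycinnamoyl]-2-(phenylselanyl)quinate F9, which cannot revert to the oxirane and can be purified. Bu3SnH/AIBN in toluene at 80 °C should then cleave the C–Se bond and give 14.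

Step 6. Acylation of O4, which is flanked by the bulky silyl ether on O3 and the new ester on O5, may stall at the 5-monoester, and forcing it with DMAP may transfer acetyl groups from the aryl acetates. The fallback builds the cinnamate on the ring oxygens instead of attaching it. It sets out from 6 and comes back at 10. 2,2-Dimethyl-1,3-dioxane-4,6-dione (Meldrum's acid, two equivalents consumed) in toluene at 80 °C is a small, thermally activated acyl donor. It should give tert-butyl 4,5-di-O-(carboxyacetyl)-3-O-(tert-butyldiphenylsilyl)shikimate F10. Knoevenagel–Doebner condensation of both malonate half-esters with 4-hydroxybenzaldehyde (two equivalents consumed; pyridine, catalytic piperidine, 50 °C, loss of CO2) should give tert-butyl 4,5-di-O-[(E)-4-hydroxycinnamoyl]-3-O-(tert-butyldiphenylsilyl)shikimate F11. Ac2O/pyridine should then acetylate the two phenols and give 10.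

Further compounds

F1 | step 8 | (−)-quinic acid (purchased) | O[C@@H]1[C@H](O)C[C@@](O)(C(=O)O)C[C@H]1O
F2 | step 8 | methyl 4,5-O-[(2S,3S)-2,3-dimethoxybutane-2,3-diyl]quinate | COC(=O)[C@]1(O)C[C@@H](O)[C@H]2O[C@](C)(OC)[C@@](C)(OC)O[C@@H]2C1
F3 | step 8 | methyl 3-O-(tert-butyldiphenylsilyl)-4,5-O-[(2S,3S)-2,3-dimethoxybutane-2,3-diyl]quinate | COC(=O)[C@]1(O)C[C@@H](O[Si](c3ccccc3)(c4ccccc4)C(C)(C)C)[C@H]2O[C@](C)(OC)[C@@](C)(OC)O[C@@H]2C1
F4 | step 8 | lithium 3-O-(tert-butyldiphenylsilyl)-4,5-O-[(2S,3S)-2,3-dimethoxybutane-2,3-diyl]quinate | [Li+].[O-]C(=O)[C@]1(O)C[C@@H](O[Si](c3ccccc3)(c4ccccc4)C(C)(C)C)[C@H]2O[C@](C)(OC)[C@@](C)(OC)O[C@@H]2C1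
F5 | step 8 | 3-O-(tert-butyldiphenylsilyl)quinic acid | O[C@@H]1[C@H](O[Si](c2ccccc2)(c3ccccc3)C(C)(C)C)C[C@@](O)(C(=O)O)C[C@H]1O
F6 | step 8 | tert-butyl 3-O-(tert-butyldiphenylsilyl)quinate | O[C@@H]1[C@H](O[Si](c2ccccc2)(c3ccccc3)C(C)(C)C)C[C@@](O)(C(=O)OC(C)(C)C)C[C@H]1O
F7 | step 8 | tert-butyl 4,5-di-O-[(E)-4-acetoxycinnamoyl]-3-O-(tert-butyldiphenylsilyl)quinate | O=C(/C=C/c1ccc(OC(C)=O)cc1)O[C@@H]2[C@H](O[Si](c5ccccc5)(c6ccccc6)C(C)(C)C)C[C@@](O)(C(=O)OC(C)(C)C)C[C@H]2OC(=O)/C=C/c3ccc(OC(C)=O)cc3
F8 | step 9 | tert-butyl 4,5-di-O-[(E)-4-acetoxycinnamoyl]-2-(phenylselanyl)-1,3-bis-O-(trimethylsilyl)quinate | O=C(/C=C/c1ccc(OC(C)=O)cc1)O[C@@H]2[C@H](O[Si](C)(C)C)[C@@H]([Se]c4ccccc4)[C@@](O[Si](C)(C)C)(C(=O)OC(C)(C)C)C[C@H]2OC(=O)/C=C/c3ccc(OC(C)=O)cc3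
F9 | step 9 | tert-butyl 4,5-di-O-[(E)-4-acetoxycinnamoyl]-2-(phenylselanyl)quinate | O=C(/C=C/c1ccc(OC(C)=O)cc1)O[C@@H]2[C@H](O)[C@@H]([Se]c4ccccc4)[C@@](O)(C(=O)OC(C)(C)C)C[C@H]2OC(=O)/C=C/c3ccc(OC(C)=O)cc3
F10 | step 6 | tert-butyl 4,5-di-O-(carboxyacetyl)-3-O-(tert-butyldiphenylsilyl)shikimate | O=C(CC(=O)O)O[C@@H]1[C@H](O[Si](c2ccccc2)(c3ccccc3)C(C)(C)C)C=C(C(=O)OC(C)(C)C)C[C@H]1OC(=O)CC(=O)O
F11 | step 6 | tert-butyl 4,5-di-O-[(E)-4-hydroxycinnamoyl]-3-O-(tert-butyldiphenylsilyl)shikimate | O=C(/C=C/c1ccc(O)cc1)O[C@@H]2[C@H](O[Si](c5ccccc5)(c6ccccc6)C(C)(C)C)C=C(C(=O)OC(C)(C)C)C[C@H]2OC(=O)/C=C/c3ccc(O)cc3
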